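**Retrosynthetic overview**

- The strategy rests on ring C. C2 carries the 4-hydroxyphenyl ring B (beta to the C4 carbonyl) and C3 carries the hydroxyl (alpha to it), trans to each other. This vicinal aryl/oxygen pair is cut at C2–C1' and C3–O, leading back to the C2=C3 bond of a flat, achiral 5,7-dioxygenated chromone.
- Both bonds are to be formed in one flask: enantioselective rhodium-catalysed transfer of a 4-silyloxyphenyl group from zinc to C2 with silyl trapping at O4, then Rubottom oxidation of the enol ether at C3.
- The O7–CH2 bond is cut last (Mitsunobu), to an (E)-4-silyloxy-3-methylbut-2-en-1-ol made from prenyl acetate. The O5/O7 benzyl ethers are removed before the alkene arrives; the silyl ethers on O4' and on the side chain are removed at the end.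
- Ring order: ring A is bought (phloroacetophenone), ring C is closed early as the chromone (enaminone cyclisation), ring B is attached at C2 in the key step, and no ring is formed afterwards.

Key step: step 6

Remark: the sense of induction of the rhodium/(S)-BINAP catalyst on the chromone is assumed to follow that on cyclic enones, 2,3-dihydro-4-pyridones and 4-quinolones; if a test run shows the opposite sense, (R)-BINAP is used and nothing else changes.

**Route**

Step 1
Reactants: 1 2,4,6-trihydroxyacetophenone
Product: 2 1-[2,4-bis(benzyloxy)-6-hydroxyphenyl]ethan-1-one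
Conditions: BnBr (2.05 equiv), K2CO3 (2.2 equiv), DMF, 0 → 23 °C
Reagents that add atoms: benzyl bromide BrCc1ccccc1
Why: Williamson etherification in which the hydroxyl hydrogen-bonded to the acetyl carbonyl is the least acidic and least nucleophilic, so two equivalents of halide should cap the para and the free ortho phenol and leave the chelated one.

Step 2
Reactants: 2 1-[2,4-bis(benzyloxy)-6-hydroxyphenyl]ethan-1-one; 3 N,N-dimethylformamide dimethyl acetal
Product: 4 (E)-1-[2,4-bis(benzyloxy)-6-hydroxyphenyl]-3-(dimethylamino)prop-2-en-1-one
Conditions: 3 (3 equiv), toluene, 95 °C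
Reagents that add atoms: none
Why: condensation of the methyl ketone with the amide acetal (enaminone formation) with loss of two molecules of methanol installs the one carbon that becomes C2.

Step 3
Reactants: 4 (E)-1-[2,4-bis(benzyloxy)-6-hydroxyphenyl]-3-(dimethylamino)prop-2-en-1-one
Product: 5 5,7-bis(benzyloxy)-4H-chromen-4-one
Conditions: conc. aq. HCl, CH2Cl2, 23 → 40 °C
Reagents that add atoms: none
Why: acid-promoted 6-endo oxa-Michael addition of the phenol to the protonated enaminone followed by elimination of dimethylamine closes ring C as the chromone, and the benzyl ethers tolerate the brief aqueous acid.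

Step 4
Reactants: 6 4-bromophenol
Product: 7 (4-bromophenoxy)triisopropylsilane
Conditions: TIPSCl (1.1 equiv), imidazole (2.2 equiv), DMF, 23 °C
Reagents that add atoms: chlorotriisopropylsilane CC(C)[Si](Cl)(C(C)C)C(C)C
Why: imidazole-mediated silylation of a phenol gives a bulky aryl silyl ether that withstands organolithium, organozinc, hydrogenolysis and Mitsunobu conditions.

Step 5
Reactants: 7 (4-bromophenoxy)triisopropylsilane
Product: 9 [4-(triisopropylsilyloxy)phenyl]zinc chloride kept as a titrated THF solution, via aryllithium 8 (not isolated)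
Conditions: n-BuLi (1.05 equiv), THF, −78 °C; ZnCl2 (1.1 equiv, THF), −78 → 23 °C
Reagents that add atoms: zinc chloride Cl[Zn]Cl (zinc and chloride of 9); n-butyllithium [Li]CCCC (lithium of intermediate 8 only)
Why: bromine–lithium exchange is fast at −78 °C for an aryl bromide, and transmetalation to ZnCl2 gives an arylzinc chloride that does not add to ketones without a catalyst.

Step 6
Reactants: 5 5,7-bis(benzyloxy)-4H-chromen-4-one; 9 [4-(triisopropylsilyloxy)phenyl]zinc chloride
Product: 13 (2R,3R)-5,7-bis(benzyloxy)-3-hydroxy-2-[4-(triisopropylsilyloxy)phenyl]chroman-4-one, via silyl enol ether 10 (not isolated), via silyloxy epoxide 11 (not isolated), via 3-O-trimethylsilyl ketol 12 (not isolated)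
Conditions: [RhCl(C2H4)2]2 (2.5 mol%), (S)-BINAP (5.5 mol%), THF, 20 °C; 9 (1.5 equiv), Me3SiCl (1.5 equiv), 20 °C; volatiles removed in the same flask, CH2Cl2; DMDO (acetone solution, ca. 2.2 equiv), −40 → 0 °C; aq. citric acid, MeOH, 0 °C
Reagents that add atoms: dimethyldioxirane CC1(C)OO1 (the C3 oxygen); chlorotrimethylsilane C[Si](C)(C)Cl (silicon carried only in intermediates 10 to 12)
Why: Proposed new method: arylzinc chloride 9 transmetalates to the chloride-bridged monovalent rhodium complex [RhCl((S)-binap)]2, the aryl–rhodium species inserts the C2=C3 bond of chromone 5 with the aryl group going to C2, and Me3SiCl silylates the rhodium enolate on oxygen to release neutral silyl enol ether 10 and return Rh–Cl, so the free flavanone enolate, which would open to the chalcone by retro-oxa-Michael reaction, never forms. The closest known reaction types are the rhodium/BINAP-catalysed asymmetric 1,4-addition of arylzinc chlorides with Me3SiCl to 4-quinolones and 2,3-dihydro-4-pyridones, the rhodium- or palladium-catalysed asymmetric 1,4-addition of arylboronic acids to chromones, and the Rubottom oxidation of flavanone silyl enol ethers. Dimethyldioxirane then epoxidises the electron-rich C3=C4 enol ether to 11, which opens to the oxocarbenium ion and passes by 1,4-silyl shift to 12, and mild acid frees the 3-OH; no ring is closed, only the C2–C1' and C3–O bonds are made on the existing ring C. C2 is set by the catalyst alone because 5 is flat and achiral: (S)-BINAP is expected to give the (2S)-enol ether, which becomes the 2R series once C3 bears oxygen. C3 is set by the substrate, since the oxidant approaches the enol ether face anti to the C2 aryl group to give the 2,3-trans ketol, and any cis isomer should equilibrate through the C3 enol to the diequatorial trans compound. The step needs enantioface selectivity at C2 (ligand), 1,4- over 1,2-addition (soft aryl–rhodium, arylzinc inert to the carbonyl) and anti selectivity at C3 (shielding by the C2 aryl group).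

Step 7
Reactants: 13 (2R,3R)-5,7-bis(benzyloxy)-3-hydroxy-2-[4-(triisopropylsilyloxy)phenyl]chroman-4-one
Product: 14 (2R,3R)-3,5,7-trihydroxy-2-[4-(triisopropylsilyloxy)phenyl]chroman-4-one
Conditions: H2 (1 atm), Pd/C (10 wt%), EtOAc, 23 °C, stopped at full conversion
Reagents that add atoms: none
Why: catalytic hydrogenolysis of the two aryl benzyl ethers under neutral conditions should spare the aryl silyl ether, the aryl ketone and the benzylic C2–O1 bond and touches neither stereocentre.

Step 8
Reactants: 15 prenyl acetate (3-methylbut-2-en-1-yl acetate)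
Product: 17 (E)-4-hydroxy-3-methylbut-2-en-1-yl acetate, via enal 16 (not isolated)
Conditions: SeO2 (0.3 equiv), t-BuOOH (2 equiv), CH2Cl2, 23 °C; then NaBH4, MeOH, 0 °C on the crude mixture
Reagents that add atoms: selenium dioxide O=[Se]=O (delivers the oxygen, recycled); tert-butyl hydroperoxide CC(C)(C)OO (terminal oxidant)
Why: Riley allylic oxidation by ene reaction and [2,3]-sigmatropic shift selects the methyl group trans to the chain of the trisubstituted alkene and so gives the E allylic alcohol, while borohydride at 0 °C returns over-oxidised enal 16 to the same alcohol without cleaving the acetate.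

Step 9
Reactants: 17 (E)-4-hydroxy-3-methylbut-2-en-1-yl acetate
Product: 18 (E)-4-(tert-butyldimethylsilyloxy)-3-methylbut-2-en-1-yl acetate
Conditions: TBSCl (1.1 equiv), imidazole (2.2 equiv), CH2Cl2, 23 °C
Reagents that add atoms: tert-butyldimethylsilyl chloride CC(C)(C)[Si](C)(C)Cl
Why: standard imidazole-mediated silylation of a primary allylic alcohol, with no effect on the alkene geometry.

Step 10
Reactants: 18 (E)-4-(tert-butyldimethylsilyloxy)-3-methylbut-2-en-1-yl acetate
Product: 19 (E)-4-(tert-butyldimethylsilyloxy)-3-methylbut-2-en-1-ol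
Conditions: K2CO3 (0.2 equiv), MeOH, 0 → 23 °C
Reagents that add atoms: none
Why: base-catalysed transesterification with methanol removes the acetate while the primary silyl ether survives the short, cold exposure.

Step 11
Reactants: 14 (2R,3R)-3,5,7-trihydroxy-2-[4-(triisopropylsilyloxy)phenyl]chroman-4-one; 19 (E)-4-(tert-butyldimethylsilyloxy)-3-methylbut-2-en-1-ol
Product: 20 (2R,3R)-7-{[(E)-4-(tert-butyldimethylsilyloxy)-3-methylbut-2-en-1-yl]oxy}-3,5-dihydroxy-2-[4-(triisopropylsilyloxy)phenyl]chroman-4-one
Conditions: PPh3 (1.2 equiv), DIAD (1.2 equiv), 19 (1.1 equiv), THF, 0 → 23 °C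
Reagents that add atoms: none
Why: Mitsunobu etherification in which the 7-OH is the most acidic and only non-chelated phenol, the primary allylic alcohol is activated ahead of the hindered secondary 3-OH, substitution occurs at the primary carbon so the E alkene is kept, and the absence of base protects ring C and the C2/C3 stereocentres.

Step 12
Reactants: 20 (2R,3R)-7-{[(E)-4-(tert-butyldimethylsilyloxy)-3-methylbut-2-en-1-yl]oxy}-3,5-dihydroxy-2-[4-(triisopropylsilyloxy)phenyl]chroman-4-one
Product: 21 (2R,3R)-3,5-dihydroxy-7-{[(E)-4-hydroxy-3-methylbut-2-en-1-yl]oxy}-2-(4-hydroxyphenyl)chroman-4-one (target)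
Conditions: Bu4NF/AcOH (1:1, 4 equiv), THF, 0 → 23 °C
Reagents that add atoms: none
Why: acetic acid-buffered fluoride desilylation should cleave both the aryl triisopropylsilyl ether and the primary tert-butyldimethylsilyl ether while keeping the medium non-basic, so ring opening, C2/C3 epimerisation and air oxidation to the flavonol are avoided.

**Compound list**

1 | 2,4,6-trihydroxyacetophenone | CC(=O)c1c(O)cc(O)cc1O | starting material
2 | 1-[2,4-bis(benzyloxy)-6-hydroxyphenyl]ethan-1-one | CC(=O)c1c(O)cc(OCc2ccccc2)cc1OCc1ccccc1 | intermediate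
3 | N,N-dimethylformamide dimethyl acetal | COC(OC)N(C)C | starting material
4 | (E)-1-[2,4-bis(benzyloxy)-6-hydroxyphenyl]-3-(dimethylamino)prop-2-en-1-one | CN(C)/C=C/C(=O)c1c(O)cc(OCc2ccccc2)cc1OCc1ccccc1 | intermediate
5 | 5,7-bis(benzyloxy)-4H-chromen-4-one | O=c1ccoc2cc(OCc3ccccc3)cc(OCc3ccccc3)c12 | intermediate
6 | 4-bromophenol | Oc1ccc(Br)cc1 | starting material
7 | (4-bromophenoxy)triisopropylsilane | CC(C)[Si](Oc1ccc(Br)cc1)(C(C)C)C(C)C | intermediate
8 | [4-(triisopropylsilyloxy)phenyl]lithium | [Li]c1ccc(O[Si](C(C)C)(C(C)C)C(C)C)cc1 | intermediate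
9 | [4-(triisopropylsilyloxy)phenyl]zinc chloride | Cl[Zn]c1ccc(O[Si](C(C)C)(C(C)C)C(C)C)cc1 | intermediate
10 | (S)-5,7-bis(benzyloxy)-2-[4-(triisopropylsilyloxy)phenyl]-4-(trimethylsilyloxy)-2H-chromene | C(c1ccccc1)Oc1cc(OCc2ccccc2)c2c(c1)O[C@H](c1ccc(O[Si](C(C)C)(C(C)C)C(C)C)cc1)C=C2O[Si](C)(C)C | intermediate
11 | 5,7-bis(benzyloxy)-3,4-epoxy-2-[4-(triisopropylsilyloxy)phenyl]-4-(trimethylsilyloxy)chromane, C2 as in 10, epoxide oxygen on the face opposite the C2 aryl group | C(c1ccccc1)Oc1cc(OCc2ccccc2)c2c(c1)O[C@H](c1ccc(O[Si](C(C)C)(C(C)C)C(C)C)cc1)[C@H]3O[C@@]23O[Si](C)(C)C | intermediate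
12 | (2R,3R)-5,7-bis(benzyloxy)-2-[4-(triisopropylsilyloxy)phenyl]-3-(trimethylsilyloxy)chroman-4-one | C(c1ccccc1)Oc1cc(OCc2ccccc2)c2c(c1)O[C@H](c1ccc(O[Si](C(C)C)(C(C)C)C(C)C)cc1)[C@@H](O[Si](C)(C)C)C2=O | intermediate
13 | (2R,3R)-5,7-bis(benzyloxy)-3-hydroxy-2-[4-(triisopropylsilyloxy)phenyl]chroman-4-one | C(c1ccccc1)Oc1cc(OCc2ccccc2)c2c(c1)O[C@H](c1ccc(O[Si](C(C)C)(C(C)C)C(C)C)cc1)[C@@H](O)C2=O | intermediate
14 | (2R,3R)-3,5,7-trihydroxy-2-[4-(triisopropylsilyloxy)phenyl]chroman-4-one | Oc1cc(O)c2c(c1)O[C@H](c1ccc(O[Si](C(C)C)(C(C)C)C(C)C)cc1)[C@@H](O)C2=O | intermediate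
15 | prenyl acetate (3-methylbut-2-en-1-yl acetate) | CC(C)=CCOC(C)=O | starting material
16 | (E)-4-acetoxy-2-methylbut-2-enal (over-oxidation product, reduced in the same operation) | CC(=O)OC/C=C(\C)C=O | intermediate
17 | (E)-4-hydroxy-3-methylbut-2-en-1-yl acetate | CC(=O)OC/C=C(\C)CO | intermediate
18 | (E)-4-(tert-butyldimethylsilyloxy)-3-methylbut-2-en-1-yl acetate | CC(=O)OC/C=C(\C)CO[Si](C)(C)C(C)(C)C | intermediate
19 | (E)-4-(tert-butyldimethylsilyloxy)-3-methylbut-2-en-1-ol | C/C(=C\CO)CO[Si](C)(C)C(C)(C)C | intermediate
20 | (2R,3R)-7-{[(E)-4-(tert-butyldimethylsilyloxy)-3-methylbut-2-en-1-yl]oxy}-3,5-dihydroxy-2-[4-(triisopropylsilyloxy)phenyl]chroman-4-one | C/C(=C\COc1cc(O)c2c(c1)O[C@H](c1ccc(O[Si](C(C)C)(C(C)C)C(C)C)cc1)[C@@H](O)C2=O)CO[Si](C)(C)C(C)(C)C | intermediate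
21 | (2R,3R)-3,5-dihydroxy-7-{[(E)-4-hydroxy-3-methylbut-2-en-1-yl]oxy}-2-(4-hydroxyphenyl)chroman-4-one | C/C(=C\COc1cc(O)c2c(c1)O[C@H](c1ccc(O)cc1)[C@@H](O)C2=O)CO | target

**Step count and risks**

Total step count: 12. Longest linear sequence: 7 steps (steps 1, 2, 3, 6, 7, 11, 12).

Steps most likely to fail:

1. Step 6 (the step carrying the new-method label). Several processes could go wrong:
   - insertion into the electron-rich 5,7-dialkoxychromone may be sluggish;
   - a racemic background arylation through a silyl-activated benzopyrylium species may erode the enantioselectivity;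
   - the enol ether may be protodesilylated before oxidation, which leaves C3 without oxygen;
   - the oxidant may be consumed by zinc, rhodium and phosphine residues or may attack the electron-rich ring A.

   The fallback uses known chemistry, sets out from bromide 7 and chromone 5, and rejoins the route at silyl enol ether 10. Bromide 7 is lithiated (n-BuLi, THF, −78 °C), borylated with B(OiPr)3 and hydrolysed with dilute HCl to [4-(triisopropylsilyloxy)phenyl]boronic acid F1. This acid is added to 5 by the rhodium-catalysed asymmetric 1,4-addition of arylboronic acids to chromones ([Rh(OH)(cod)]2 with an electron-poor atropisomeric bisphosphine of the BIPHEP class, toluene/water). The ligand antipode is chosen to give (S)-5,7-bis(benzyloxy)-2-[4-(triisopropylsilyloxy)phenyl]chroman-4-one F2, which is isolated and, if needed, enriched by crystallisation. Soft enolisation of this flavanone with Me3SiOTf and Et3N in CH2Cl2 at 0 °C gives 10 without a free enolate. Oxidation of 10 with dimethyldioxirane and mild acid, as in the second half of step 6, then gives 13.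

2. Step 11. The redox condensation may activate the secondary 3-OH in competition with the primary allylic alcohol, leading to dehydration or self-condensation. Alkylation at carbon on ring A or allylic transposition may also occur, and separation from the phosphine oxide and hydrazide may be difficult. The fallback replaces the redox condensation by a phenoxide alkylation; it sets out from alcohol 19 and triol 14 and rejoins the route at 20. Alcohol 19 is converted by the Appel reaction (CBr4, PPh3, CH2Cl2, 0 °C) into (E)-[(4-bromo-2-methylbut-2-en-1-yl)oxy](tert-butyl)dimethylsilane F3. Triol 14 is then alkylated with this bromide using K2CO3 (1.1 equiv) in acetone at 23 °C, where only the 7-phenoxide should form and no alcohol is activated.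

3. Step 7. Hydrogenation may go too far: the benzylic C2–O1 bond may be cleaved (ring opening towards a dihydrochalcone), the C4 ketone may be reduced, or the reaction may stall through poisoning of the catalyst by metal or phosphine residues. The fallback replaces hydrogenolysis by a non-reductive Lewis-acid dealkylation; it sets out from 13 and rejoins the route directly at 14. Compound 13 is treated with BCl3 and pentamethylbenzene as benzyl-cation scavenger in CH2Cl2 at −78 °C, conditions that cleave aryl benzyl ethers (the chelating 5-O-benzyl first) and are expected to spare the aryl silyl ether, the ketone and ring C. This fallback passes through no compound outside the list (none F0).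

**Further compounds**

F1 | step 6 | [4-(triisopropylsilyloxy)phenyl]boronic acid | OB(O)c1ccc(O[Si](C(C)C)(C(C)C)C(C)C)cc1
F2 | step 6 | (S)-5,7-bis(benzyloxy)-2-[4-(triisopropylsilyloxy)phenyl]chroman-4-one | C(c1ccccc1)Oc1cc(OCc2ccccc2)c2c(c1)O[C@H](c1ccc(O[Si](C(C)C)(C(C)C)C(C)C)cc1)CC2=O
F3 | step 11 | (E)-[(4-bromo-2-methylbut-2-en-1-yl)oxy](tert-butyl)dimethylsilane | C/C(=C\CBr)CO[Si](C)(C)C(C)(C)C
F0 | step 7 | none | none
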